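The target is read as mesquitol-(4α→8)-catechin. The upper unit is 2R,3S,4S (2,3-trans, 3,4-trans, 2,4-cis) and the lower unit is (+)-catechin (2R,3S).

## Retrosynthetic overview

1. The target comes from eightfold O-debenzylation of its octabenzyl ether.
2. The octabenzyl ether comes from forming the upper C4–lower C8 bond by anti opening of a transient C3–C4 oxirane, a ring absent from the target. The oxirane is made in the same flask from a (2S)-flav-3-ene and is opened by C8 of tetra-O-benzylcatechin; this net anti oxy-arylation of C3=C4 makes the interflavan bond, installs the C3 hydroxyl and sets C3 and C4 from the single C2 stereocentre.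
3. Enabling feature: upper C4 is benzylic on an A ring whose C7 oxygen (para to C4a) and pyran O1 (on C8a, ortho to C4a) can carry positive charge, and it stands trans to the C3–OH, which is the retron of an epoxide opening. Lower C8 lies between O1 and the C7 oxygen of a phloroglucinol-type A ring and is its most nucleophilic carbon.
4. The (2S)-flav-3-ene comes from enantioselective aryl boronate addition to the benzopyrylium ion of a 2-ethoxy-2H-chromene, which comes from the lactol of daphnetin. The nucleophile comes from (+)-catechin.
5. Ring order: all six rings of the target are bought (upper A/C from daphnetin, upper B from the boronic acid, the lower three from catechin). The only ring formed is the oxirane, and it is opened in the step that makes it.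

Key step: step 7

Assumption: the sense of induction of the tartaric-acid-derived catalyst with this boronate is not presupposed. Both antipodes are accessible from L- and D-tartaric acid, and the one that delivers the (2S)-flavene is used.

## Route

Step 1
Reactants: 1 daphnetin (7,8-dihydroxycoumarin)
Product: 2 7,8-bis(benzyloxy)-2H-chromen-2-one
Conditions: BnBr (2.3 equiv), K2CO3, DMF, rt → 50 °C
Reagents that add atoms: benzyl bromide, BrCc1ccccc1
Why: Williamson ether synthesis should alkylate both catechol phenols while the lactone is inert to K2CO3 in DMF, and no stereocentre is involved.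

Step 2
Reactants: 2 7,8-bis(benzyloxy)-2H-chromen-2-one
Product: 3 (±)-7,8-bis(benzyloxy)-2H-chromen-2-ol (lactol)
Conditions: DIBAL-H (1.1 equiv), CH2Cl2, −78 °C; aq. Rochelle salt
Reagents that add atoms: none
Why: Partial DIBAL-H reduction of a lactone should stop at the lactol because the aluminium hemiacetal persists at −78 °C, and the new C2 centre is racemic and of no consequence since it is ionised later.

Step 3
Reactants: 3 (±)-7,8-bis(benzyloxy)-2H-chromen-2-ol
Product: 4 (±)-7,8-bis(benzyloxy)-2-ethoxy-2H-chromene
Conditions: EtOH, PPTS (cat.), 4 Å MS, rt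
Reagents that add atoms: ethanol, CCO
Why: Acid-catalysed acetalisation through the 7-alkoxy-stabilised 1-benzopyrylium ion should give the 2-ethoxy acetal as a racemate whose C2 configuration is erased in step 5.

Step 4
Reactants: 5 [3,4-bis(benzyloxy)phenyl]boronic acid
Product: 6 diethyl [3,4-bis(benzyloxy)phenyl]boronate
Conditions: EtOH (excess), toluene, 4 Å MS, rt; concentrate
Reagents that add atoms: ethanol, CCO
Why: Dehydrative esterification of a boronic acid should give the exchange-labile diethyl boronate that the chiral diol-acid catalyst of step 5 needs.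

Step 5
Reactants: 4 (±)-7,8-bis(benzyloxy)-2-ethoxy-2H-chromene; 6 diethyl [3,4-bis(benzyloxy)phenyl]boronate
Product: 7 (2S)-7,8-bis(benzyloxy)-2-[3,4-bis(benzyloxy)phenyl]-2H-chromene (tetra-O-benzyl flav-3-ene)
Conditions: 6 (1.5 equiv), tartaric-acid-derived α,β-dihydroxy acid monoamide (5–10 mol %), Yb(OTf)3 (5 mol %), EtOAc, −20 °C
Reagents that add atoms: none
Why: In this enantioselective boronate addition to a chromene acetal (Petasis-type aryl transfer to a 1-benzopyrylium ion under chiral Brønsted acid/lanthanide triflate co-catalysis), the chiral dioxaborolane "ate" complex should deliver the aryl group to one face of C2 and so set the (2S) centre.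

Step 6
Reactants: 8 (+)-catechin
Product: 9 (2R,3S)-5,7,3',4'-tetra-O-benzylcatechin (3-OH free)
Conditions: BnBr (4.4 equiv), K2CO3, DMF, 0 °C → rt, Ar
Reagents that add atoms: benzyl bromide, BrCc1ccccc1
Why: Williamson ether synthesis with a weak base should benzylate only the four phenols, leave the secondary 3-OH free and leave C2 and C3 from the chiral pool untouched.

Step 7
Reactants: 7 (2S)-tetra-O-benzyl flav-3-ene; 9 tetra-O-benzylcatechin
Product: 11 octa-O-benzyl mesquitol-(4α→8)-catechin, via flavene oxide 10 (not isolated)
Conditions: DMDO (1.1 equiv, acetone), CH2Cl2, −40 °C; volatiles off in vacuo below −20 °C; then 9 (2.5 equiv), CH2Cl2, 4 Å MS, −78 °C, BF3·OEt2 (0.2 equiv) added last, → −40 °C; Et3N quench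
Reagents that add atoms: dimethyldioxirane, CC1(C)OO1
Why: Proposed new method: DMDO should transfer oxygen in a concerted spiro transition state to the electron-rich C3=C4 styrene bond of 7 and so close the only new ring, the transient oxirane of 10 (concerted [2+1] oxygen transfer), after which BF3 binds the oxirane oxygen, the C4–O bond loosens because the charge at C4 is carried by the C7 benzyloxy group (para to C4a) and by O1 (on C8a, ortho to C4a), C8 of 9 attacks C4 in a Friedel–Crafts alkylation, and the arenium proton ends on the C3 oxygen, so the promoter is catalytic and every atom of 10 and 9 stays in 11. The closest known reaction types are the DMDO epoxidation of glycals followed by Lewis-acid opening of the 1,2-anhydrosugar at its oxocarbenium-like carbon, the Lewis-acid or fluoroalcohol promoted opening of styrene oxides by 1,3,5-trialkoxybenzenes with inversion at the benzylic carbon, and the Lewis-acid condensation of C4-oxygenated benzylated flavan-3-ols with 9; what has not been shown is a flav-3-ene oxide as the C4 electrophile for an interflavan bond. C3 (S) is fixed by the face of oxygen transfer, which the C2 aryl group next to the alkene directs to the opposite face (2,3-trans), and C4 (S) is fixed by anti opening, an outcome on which the SN2-like path (inversion) and the SN1-like path (attack on the C4 cation opposite the BF3-bound C3 alkoxide) converge (3,4-trans, 2,4-cis). Site selectivity in the electrophile (C4, not C3) follows from the benzylic, doubly oxygen-stabilised character of C4, and in the nucleophile (C8, not C6) from C8 lying between the ring oxygen O1 and one benzyloxy group while C6 is crowded by two benzyloxy groups. Self-condensation of the electrophile should be slow because its 7,8-dioxygenated A ring lacks the mutually reinforcing 1,3,5-oxygen pattern of 9, a second alkylation of 11 at its C6 is held back by the excess of 9, and C4–O adducts with the free 3-hydroxyl groups re-ionise under BF3 and drain to the C–C product. The competing Meinwald-type 1,2-shift of 10 is countered by adding the promoter last, at −78 °C, to a concentrated mixture of 10 and 9.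

Step 8
Reactants: 11 octa-O-benzyl mesquitol-(4α→8)-catechin
Product: 12 mesquitol-(4α→8)-catechin (target)
Conditions: H2 (1 atm), Pd(OH)2/C, THF/MeOH/H2O, rt; filtration and lyophilisation under Ar
Reagents that add atoms: none
Why: Heterogeneous hydrogenolysis should cleave the eight aryl benzyl ethers while the ring-bound C2–O1 ethers and the hindered C4–C8 bond persist, as is usual for benzylated flavan-3-ol dimers, so no stereocentre is touched.

## Compound list

1 | daphnetin (7,8-dihydroxycoumarin) | O=C1C=Cc2ccc(O)c(O)c2O1 | starting material
2 | 7,8-bis(benzyloxy)-2H-chromen-2-one | O=C1C=Cc2ccc(OCc3ccccc3)c(OCc3ccccc3)c2O1 | intermediate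
3 | (±)-7,8-bis(benzyloxy)-2H-chromen-2-ol (racemic lactol) | OC1C=Cc2ccc(OCc3ccccc3)c(OCc3ccccc3)c2O1 | intermediate
4 | (±)-7,8-bis(benzyloxy)-2-ethoxy-2H-chromene (racemic acetal) | CCOC1C=Cc2ccc(OCc3ccccc3)c(OCc3ccccc3)c2O1 | intermediate
5 | [3,4-bis(benzyloxy)phenyl]boronic acid | OB(O)c1ccc(OCc2ccccc2)c(OCc2ccccc2)c1 | starting material
6 | diethyl [3,4-bis(benzyloxy)phenyl]boronate | CCOB(OCC)c1ccc(OCc2ccccc2)c(OCc2ccccc2)c1 | intermediate
7 | (2S)-7,8-bis(benzyloxy)-2-[3,4-bis(benzyloxy)phenyl]-2H-chromene | c1ccccc1COc1ccc([C@H]2Oc3c(ccc(OCc4ccccc4)c3OCc3ccccc3)C=C2)cc1OCc1ccccc1 | intermediate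
8 | (+)-catechin (2R,3S) | c1c(O)cc(O)c2c1O[C@H](c1ccc(O)c(O)c1)[C@@H](O)C2 | starting material
9 | (2R,3S)-5,7,3',4'-tetra-O-benzylcatechin | c1c(OCc3ccccc3)cc(OCc3ccccc3)c2c1O[C@H](c1ccc(OCc3ccccc3)c(OCc3ccccc3)c1)[C@@H](O)C2 | intermediate
10 | 3,4-epoxide of 7, oxirane oxygen on the face opposite the 2-aryl group | c1ccccc1COc1ccc([C@H]2Oc3c(ccc(OCc4ccccc4)c3OCc3ccccc3)[C@@H]3O[C@H]23)cc1OCc1ccccc1 | intermediate
11 | octa-O-benzyl mesquitol-(4α→8)-catechin (upper 2R,3S,4S; lower 2R,3S; both 3-OH free) | c1ccccc1COc1ccc([C@H]2Oc3c(ccc(OCc4ccccc4)c3OCc3ccccc3)[C@@H](c3c(OCc4ccccc4)cc(OCc4ccccc4)c4c3O[C@H](c3ccc(OCc5ccccc5)c(OCc5ccccc5)c3)[C@@H](O)C4)[C@@H]2O)cc1OCc1ccccc1 | intermediate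
12 | (2R,3S,4S)-2-(3,4-dihydroxyphenyl)-4-[(2R,3S)-2-(3,4-dihydroxyphenyl)-3,5,7-trihydroxychroman-8-yl]chroman-3,7,8-triol | Oc1ccc([C@H]2Oc3c(ccc(O)c3O)[C@@H](c3c(O)cc(O)c4c3O[C@H](c3ccc(O)c(O)c3)[C@@H](O)C4)[C@@H]2O)cc1O | target

## Step count and risks

Total step count: 8. Longest linear sequence: 6 (steps 1, 2, 3, 5, 7, 8).

**Step 7 (labelled step).**
- Risk: the labile oxirane may undergo a Meinwald-type 1,2-shift or oligomerise before it is arylated. The oxygen transfer may also show imperfect facial selectivity.
- Fallback, from 7 back to 11, known chemistry throughout: Upjohn dihydroxylation of 7 (OsO4 cat., NMO, acetone/water) should add anti to the 2-aryl group and give the 2,3-trans-3,4-cis flavan-3,4-diol F1.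
- Its benzylic 4-OH is then ionised with TiCl4 in CH2Cl2 at 0 °C in the presence of excess 9. This classical flavan-3,4-diol/flavan-3-ol condensation should deliver 11, with attack anti to the C3 oxygen.

**Step 5.**
- Risk: enantioselectivity may be low, or the electron-rich flavene may racemise through reversible C2–O1 ionisation in the presence of the lanthanide triflate.
- Fallback, from 4 and 5 back to 11, with resolution by the enantiopure coupling partner instead of asymmetric catalysis: an achiral nickel(0)/phosphine-catalysed cross-coupling of acetal 4 with boronic acid 5 should give the racemate, that is 7 together with its mirror image, the (2R)-flavene F2.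
- The mixture is taken through the step 7 protocol, in which the mirror-image flavene oxide F3 forms beside 10.
- Enantiopure 9 turns the pair into 11 and the diastereomeric dimer ent-mesquitol-(4β→8)-catechin octabenzyl ether F4. The two are separated by chromatography.

**Step 8.**
- Risk: the eightfold hydrogenolysis may stall through adsorption of partly deprotected polyphenols on the catalyst. The pyrogallol-type A ring may also oxidise in air during work-up.
- Fallback, from 11 directly to 12: non-reductive Lewis-acid debenzylation with BCl3 and pentamethylbenzene as cation scavenger in CH2Cl2 at −78 °C, with a methanol quench. The comparatively acid-stable interflavan bond of a 5-deoxy upper unit should tolerate this at low temperature.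

## Further compounds

F1 | step 7 | (2R,3S,4S)-7,8-bis(benzyloxy)-2-[3,4-bis(benzyloxy)phenyl]chromane-3,4-diol (2,3-trans-3,4-cis) | c1ccccc1COc1ccc([C@H]2Oc3c(ccc(OCc4ccccc4)c3OCc3ccccc3)[C@H](O)[C@@H]2O)cc1OCc1ccccc1
F2 | step 5 | (2R)-7,8-bis(benzyloxy)-2-[3,4-bis(benzyloxy)phenyl]-2H-chromene (enantiomer of 7) | c1ccccc1COc1ccc([C@@H]2Oc3c(ccc(OCc4ccccc4)c3OCc3ccccc3)C=C2)cc1OCc1ccccc1
F3 | step 5 | mirror-image flavene oxide (enantiomer of 10) | c1ccccc1COc1ccc([C@@H]2Oc3c(ccc(OCc4ccccc4)c3OCc3ccccc3)[C@H]3O[C@@H]23)cc1OCc1ccccc1
F4 | step 5 | ent-mesquitol-(4β→8)-catechin octabenzyl ether (upper 2S,3R,4R; lower 2R,3S) | c1ccccc1COc1ccc([C@@H]2Oc3c(ccc(OCc4ccccc4)c3OCc3ccccc3)[C@H](c3c(OCc4ccccc4)cc(OCc4ccccc4)c4c3O[C@H](c3ccc(OCc5ccccc5)c(OCc5ccccc5)c3)[C@@H](O)C4)[C@H]2O)cc1OCc1ccccc1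
F0 | step 8 | none | none
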